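**Plan**

- Ring A is numbered C1 (CO2H), C2 (OMe), C3 (side chain), C4‑H, C5‑H, C6 (O‑aryl). It is a contiguously tetrasubstituted benzene whose oxygens at C2 and C6 are meta to each other with the carboxyl carbon C1 between them, which is the pattern a vinylketene and an oxygen‑substituted alkyne assemble. The retrosynthesis therefore cuts ring A itself at C4–C5, C1–C2, C5–C6 and C2–C3.
- This leaves diazo enone 9 (C2 to C5 plus the side chain, fragment 1) and aryl ynol ether 21 (C6, C1, the future carboxyl carbon, the diaryl ether oxygen and ring B, fragment 2).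
- Forward: ring B is bought as an arene and carries its ether oxygen into the alkyne. Ring A is the only ring built, in step 13, where the two fragments are joined.
- After the annulation: O‑methylation at C2, oxidation of the C1 CH2O carbon to CO2H, hydrogenolysis of the ring B benzyl ether and global desilylation.
- The single stereocenter, (R) at the benzylic carbinol, is the carbinol carbon of (R)‑3‑hydroxy‑γ‑butyrolactone 1; its C–O bond is never broken.

Key step: step 13

Remark: the side‑chain diol is carried as its bis(triethylsilyl) ether, because triol 2 would take an acetonide on the 1,2‑diol and not on the 1,3‑diol; lactone 1 and aldehyde 10 are taken as purchasable.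

**Fragment 1: diazo enone 9**

Step 1
Reactants: 1 (R)-3-hydroxy-γ-butyrolactone [(4R)-4-hydroxyoxolan-2-one]
Product: 2 (2R)-4-methylpentane-1,2,4-triol
Conditions: MeMgBr (4 equiv), THF, 0 °C to rt; aqueous work-up
Reagents that add atoms: methylmagnesium bromide, C[Mg]Br
Why: Double Grignard addition to the lactone carbonyl, after deprotonation of the free hydroxyl, should open the ring to the tertiary carbinol without touching the stereocenter.

Step 2
Reactants: 2 (2R)-4-methylpentane-1,2,4-triol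
Product: 3 (2R)-4-methyl-1,2,4-tris(triethylsilyloxy)pentane
Conditions: TESOTf (3.6 equiv), 2,6-lutidine, CH2Cl2, −78 °C to rt
Reagents that add atoms: triethylsilyl trifluoromethanesulfonate, CC[Si](CC)(CC)OS(=O)(=O)C(F)(F)F
Why: Silylation with a silyl triflate and a hindered pyridine base is strong enough to cap the tertiary hydroxyl as well as the primary and secondary ones.

Step 3
Reactants: 3 (2R)-4-methyl-1,2,4-tris(triethylsilyloxy)pentane
Product: 5 (2R)-4-methyl-2,4-bis(triethylsilyloxy)pentanal, via alkoxysulfonium chloride 4 (not isolated)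
Conditions: (COCl)2, DMSO, CH2Cl2, −78 to −30 °C; Et3N, −78 to 0 °C
Reagents that add atoms: none
Why: Swern oxidation applied directly to a primary triethylsilyl ether: chlorodimethylsulfonium chloride attacks only the least hindered silyl ether oxygen, releases Et3SiCl and forms 4, which Et3N collapses to the aldehyde at low temperature without epimerising the α-silyloxy center.

Step 4
Reactants: 5 (2R)-4-methyl-2,4-bis(triethylsilyloxy)pentanal; 6 1-(triphenylphosphoranylidene)propan-2-one
Product: 7 (3E,5R)-7-methyl-5,7-bis(triethylsilyloxy)oct-3-en-2-one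
Conditions: toluene, 60 °C
Reagents that add atoms: none
Why: Wittig olefination with a ketone-stabilised ylide is (E)-selective and non-basic enough to leave the α-silyloxy stereocenter intact.

Step 5
Reactants: 7 (3E,5R)-7-methyl-5,7-bis(triethylsilyloxy)oct-3-en-2-one
Product: 9 (3E,5R)-1-diazo-7-methyl-5,7-bis(triethylsilyloxy)oct-3-en-2-one, via trifluoroacetyl diketone 8 (not isolated)
Conditions: LiN(SiMe3)2, THF, −78 °C; CF3CO2CH2CF3; cold dilute HCl wash; MsN3, Et3N, H2O, MeCN, rt
Reagents that add atoms: methanesulfonyl azide, CS(=O)(=O)N=[N+]=[N-]; 2,2,2-trifluoroethyl trifluoroacetate, O=C(OCC(F)(F)F)C(F)(F)F (its trifluoroacetyl group is held only in 8 and leaves again)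
Why: Detrifluoroacetylative diazo transfer: kinetic deprotonation at the methyl group and trifluoroacetylation activate that carbon for diazo transfer, which avoids the pyrazoline formation that diazomethane would cause on an enone.

**Fragment 2: aryl ynol ether 21**

Step 6
Reactants: 10 2-hydroxy-3-methoxy-5-methylbenzaldehyde
Product: 11 2,3-dihydroxy-5-methylbenzaldehyde
Conditions: BBr3, CH2Cl2, −78 to 0 °C; aqueous work-up
Reagents that add atoms: none
Why: Lewis acid demethylation of an aryl methyl ether with BBr3 is standard for ortho-vanillin-type aldehydes.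

Step 7
Reactants: 11 2,3-dihydroxy-5-methylbenzaldehyde
Product: 12 3-(benzyloxy)-2-hydroxy-5-methylbenzaldehyde
Conditions: NaH (2.2 equiv), DMSO, rt; BnBr (1.0 equiv); dilute HCl work-up
Reagents that add atoms: benzyl bromide, BrCc1ccccc1
Why: Williamson etherification of the dianion, in which the 3-phenoxide, not stabilised by chelation or conjugation to the aldehyde, is the more nucleophilic oxygen and is alkylated selectively.

Step 8
Reactants: 12 3-(benzyloxy)-2-hydroxy-5-methylbenzaldehyde; 13 trichloroethylene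
Product: 15 3-(benzyloxy)-2-[(E)-1,2-dichlorovinyloxy]-5-methylbenzaldehyde, via dichloroacetylene 14 (not isolated)
Conditions: K2CO3, DMF, 70 °C
Reagents that add atoms: none
Why: Base-mediated elimination of HCl from trichloroethylene gives dichloroacetylene, to which the phenoxide adds in anti fashion to give the (E)-dichlorovinyl ether, a known entry to aryl ynol ethers that tolerates the aldehyde.

Step 9
Reactants: 15 3-(benzyloxy)-2-[(E)-1,2-dichlorovinyloxy]-5-methylbenzaldehyde
Product: 16 {3-(benzyloxy)-2-[(E)-1,2-dichlorovinyloxy]-5-methylphenyl}methanol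
Conditions: NaBH4, MeOH/THF, 0 °C
Reagents that add atoms: none
Why: Borohydride reduction of the aldehyde does not touch the dichlorovinyl ether or the benzyl ether.

Step 10
Reactants: 16 {3-(benzyloxy)-2-[(E)-1,2-dichlorovinyloxy]-5-methylphenyl}methanol
Product: 17 tert-butyl({3-(benzyloxy)-2-[(E)-1,2-dichlorovinyloxy]-5-methylbenzyl}oxy)dimethylsilane
Conditions: TBSCl, imidazole, DMF, rt
Reagents that add atoms: tert-butyldimethylsilyl chloride, CC(C)(C)[Si](C)(C)Cl
Why: Imidazole-promoted silylation of the primary alcohol gives a benzylic silyl ether that withstands butyllithium at low temperature and later hydrogenolysis.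

Step 11
Reactants: 17 tert-butyl({3-(benzyloxy)-2-[(E)-1,2-dichlorovinyloxy]-5-methylbenzyl}oxy)dimethylsilane
Product: 20 3-{2-(benzyloxy)-6-[(tert-butyldimethylsilyloxy)methyl]-4-methylphenoxy}prop-2-yn-1-ol, via chloroethynyl ether 18 (not isolated), via lithium acetylide 19 (not isolated)
Conditions: n-BuLi (2.3 equiv), THF, −78 to −40 °C; (CH2O)n, −78 °C to rt; H2O
Reagents that add atoms: formaldehyde (from paraformaldehyde), C=O
Why: Dehydrochlorination of the dichlorovinyl ether followed by lithium–chlorine exchange gives the lithium aryloxyacetylide, which undergoes 1,2-addition to formaldehyde.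

Step 12
Reactants: 20 3-{2-(benzyloxy)-6-[(tert-butyldimethylsilyloxy)methyl]-4-methylphenoxy}prop-2-yn-1-ol
Product: 21 1-(benzyloxy)-3-[(tert-butyldimethylsilyloxy)methyl]-2-{[3-(4-methoxybenzyloxy)prop-1-yn-1-yl]oxy}-5-methylbenzene
Conditions: NaH, PMBCl, Bu4NI (cat.), THF/DMF, 0 °C to rt
Reagents that add atoms: 4-methoxybenzyl chloride, COc1ccc(CCl)cc1
Why: Williamson etherification under basic conditions spares the acid-sensitive ynol ether and gives an ether at the future C1 carbon that cannot leave as an ortho-quinone methide precursor and is orthogonal to every silyl and benzyl group.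

**Ring A and endgame**

Step 13
Reactants: 9 (3E,5R)-1-diazo-7-methyl-5,7-bis(triethylsilyloxy)oct-3-en-2-one; 21 1-(benzyloxy)-3-[(tert-butyldimethylsilyloxy)methyl]-2-{[3-(4-methoxybenzyloxy)prop-1-yn-1-yl]oxy}-5-methylbenzene
Product: 26 3-{2-(benzyloxy)-6-[(tert-butyldimethylsilyloxy)methyl]-4-methylphenoxy}-2-[(4-methoxybenzyloxy)methyl]-6-[(1R)-3-methyl-1,3-bis(triethylsilyloxy)butyl]phenol, via vinylketene 22 (not isolated), via vinylcyclobutenone 23 (not isolated), via dienylketene 24 (not isolated), via cyclohexadienone 25 (not isolated)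
Conditions: 9 (1.3 equiv, slow addition), hν (medium-pressure Hg lamp, Pyrex filter), ClCH2CH2Cl, rt; then 80 °C
Reagents that add atoms: none
Why: Light expels N2 from 9 and the alkenyl group shifts to the carbene carbon (Wolff rearrangement, bond C4–C5) to give vinylketene 22, which adds ynol ether 21 in a [2+2] cycloaddition (bonds C1–C2 and C5–C6) to give cyclobutenone 23; on warming, 23 opens in a four-electron conrotatory process to dienylketene 24. Ring A then closes by a thermally allowed six-electron disrotatory electrocyclisation of 24 (bond C2–C3) to dienone 25, which tautomerises to phenol 26. The closest known reaction type is the Danheiser benzannulation of photochemically generated vinylketenes with alkoxy- and siloxyalkynes; an aryloxyalkyne is a less electron-rich but still oxygen-activated member of the same class. No stereocenter is created, since the sp3 carbons of 23 and 25 are lost on aromatisation, and the silylated carbinol carbon is a spectator because its hydrogen is never acidified. The step needs one regiochemical outcome in the [2+2] addition, and the aryloxy oxygen secures it by polarising the triple bond so that the carbon remote from oxygen (bearing CH2OPMB) attacks the electrophilic ketene carbonyl carbon, which places the aryloxy group meta to the new hydroxyl with the CH2OPMB carbon between them. Chemoselectivity rests on full protection, since no free hydroxyl is present to trap the ketenes, and slow addition of 9 keeps the ketene concentration low against dimerisation.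

Step 14
Reactants: 26 the ring A phenol from step 13
Product: 27 1-{2-(benzyloxy)-6-[(tert-butyldimethylsilyloxy)methyl]-4-methylphenoxy}-3-methoxy-2-[(4-methoxybenzyloxy)methyl]-4-[(1R)-3-methyl-1,3-bis(triethylsilyloxy)butyl]benzene
Conditions: MeI, K2CO3, DMF, rt
Reagents that add atoms: iodomethane, CI
Why: Williamson O-methylation of the only free phenol; the alkyl silyl ethers and the benzylic ethers are inert to carbonate, and the neighbouring CH2OPMB group has no leaving-group ability.

Step 15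
Reactants: 27 the methyl ether from step 14
Product: 28 {6-[2-(benzyloxy)-6-[(tert-butyldimethylsilyloxy)methyl]-4-methylphenoxy]-2-methoxy-3-[(1R)-3-methyl-1,3-bis(triethylsilyloxy)butyl]phenyl}methanol
Conditions: DDQ, CH2Cl2/pH 7 phosphate buffer, 0 °C
Reagents that add atoms: none
Why: Oxidative cleavage of the PMB ether by DDQ (hydride abstraction and hydrolysis of the oxocarbenium ion) should leave the plain benzyl ether and the silyl ethers untouched in buffered two-phase medium; any aldehyde 29 formed by over-oxidation lies on the route.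

Step 16
Reactants: 28 the ring A benzylic alcohol from step 15
Product: 29 6-[2-(benzyloxy)-6-[(tert-butyldimethylsilyloxy)methyl]-4-methylphenoxy]-2-methoxy-3-[(1R)-3-methyl-1,3-bis(triethylsilyloxy)butyl]benzaldehyde
Conditions: Dess–Martin periodinane, pyridine, CH2Cl2, 0 °C to rt
Reagents that add atoms: none
Why: Dess–Martin oxidation converts hindered benzylic alcohols to aldehydes under near-neutral conditions that silyl ethers tolerate.

Step 17
Reactants: 29 the ring A aldehyde from step 16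
Product: 30 6-[2-(benzyloxy)-6-[(tert-butyldimethylsilyloxy)methyl]-4-methylphenoxy]-2-methoxy-3-[(1R)-3-methyl-1,3-bis(triethylsilyloxy)butyl]benzoic acid
Conditions: NaClO2, NaH2PO4, 2-methyl-2-butene, t-BuOH/H2O, rt
Reagents that add atoms: sodium chlorite, [Na+].[O-]Cl=O
Why: Pinnick oxidation uses a small oxidant that reaches a di-ortho-substituted aldehyde, and the alkene scavenger removes hypochlorous acid before it can chlorinate the electron-rich rings.

Step 18
Reactants: 30 the ring A acid from step 17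
Product: 31 6-{2-hydroxy-6-[(tert-butyldimethylsilyloxy)methyl]-4-methylphenoxy}-2-methoxy-3-[(1R)-3-methyl-1,3-bis(triethylsilyloxy)butyl]benzoic acid
Conditions: H2 (1 atm), Pd/C, EtOAc, rt
Reagents that add atoms: none
Why: Heterogeneous hydrogenolysis cleaves the phenolic benzyl ether much faster than the bulky silyl-capped benzylic C–O bonds of rings A and B; ethyl acetate is chosen because an alcoholic solvent would let Pd/C strip the triethylsilyl ethers.

Step 19
Reactants: 31 the phenol acid from step 18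
Product: 32 6-[2-hydroxy-6-(hydroxymethyl)-4-methylphenoxy]-3-[(1R)-1,3-dihydroxy-3-methylbutyl]-2-methoxybenzoic acid (CNP0452050.1)
Conditions: HF·pyridine, pyridine, THF, 0 °C to rt
Reagents that add atoms: none
Why: Fluoride-driven desilylation with pyridine-buffered HF·pyridine removes the two triethylsilyl ethers and the primary TBS ether without ionising the benzylic carbinol, so the (R) center is kept.

**Compound list**

1 | (R)-3-hydroxy-γ-butyrolactone [(4R)-4-hydroxyoxolan-2-one] | O=C1C[C@@H](O)CO1 | starting material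
2 | (2R)-4-methylpentane-1,2,4-triol | OC[C@H](O)CC(C)(C)O | intermediate
3 | (2R)-4-methyl-1,2,4-tris(triethylsilyloxy)pentane | CC[Si](CC)(CC)OC[C@H](O[Si](CC)(CC)CC)CC(C)(C)O[Si](CC)(CC)CC | intermediate
4 | dimethyl{[(2R)-4-methyl-2,4-bis(triethylsilyloxy)pentyl]oxy}sulfonium chloride | C[S+](C)OC[C@H](O[Si](CC)(CC)CC)CC(C)(C)O[Si](CC)(CC)CC.[Cl-] | intermediate
5 | (2R)-4-methyl-2,4-bis(triethylsilyloxy)pentanal | O=C[C@H](O[Si](CC)(CC)CC)CC(C)(C)O[Si](CC)(CC)CC | intermediate
6 | 1-(triphenylphosphoranylidene)propan-2-one | CC(=O)C=P(c1ccccc1)(c1ccccc1)c1ccccc1 | starting material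
7 | (3E,5R)-7-methyl-5,7-bis(triethylsilyloxy)oct-3-en-2-one | CC(=O)/C=C/[C@H](O[Si](CC)(CC)CC)CC(C)(C)O[Si](CC)(CC)CC | intermediate
8 | (5E,7R)-1,1,1-trifluoro-9-methyl-7,9-bis(triethylsilyloxy)dec-5-ene-2,4-dione | O=C(CC(=O)/C=C/[C@H](O[Si](CC)(CC)CC)CC(C)(C)O[Si](CC)(CC)CC)C(F)(F)F | intermediate
9 | (3E,5R)-1-diazo-7-methyl-5,7-bis(triethylsilyloxy)oct-3-en-2-one | [N-]=[N+]=CC(=O)/C=C/[C@H](O[Si](CC)(CC)CC)CC(C)(C)O[Si](CC)(CC)CC | intermediate
10 | 2-hydroxy-3-methoxy-5-methylbenzaldehyde | COc1cc(C)cc(C=O)c1O | starting material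
11 | 2,3-dihydroxy-5-methylbenzaldehyde | O=Cc1cc(C)cc(O)c1O | intermediate
12 | 3-(benzyloxy)-2-hydroxy-5-methylbenzaldehyde | O=Cc1cc(C)cc(OCc2ccccc2)c1O | intermediate
13 | trichloroethylene | ClC=C(Cl)Cl | starting material
14 | dichloroacetylene | ClC#CCl | intermediate
15 | 3-(benzyloxy)-2-[(E)-1,2-dichlorovinyloxy]-5-methylbenzaldehyde | O=Cc1cc(C)cc(OCc2ccccc2)c1O/C(Cl)=C\Cl | intermediate
16 | {3-(benzyloxy)-2-[(E)-1,2-dichlorovinyloxy]-5-methylphenyl}methanol | OCc1cc(C)cc(OCc2ccccc2)c1O/C(Cl)=C\Cl | intermediate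
17 | tert-butyl({3-(benzyloxy)-2-[(E)-1,2-dichlorovinyloxy]-5-methylbenzyl}oxy)dimethylsilane | CC(C)(C)[Si](C)(C)OCc1cc(C)cc(OCc2ccccc2)c1O/C(Cl)=C\Cl | intermediate
18 | 1-(benzyloxy)-3-[(tert-butyldimethylsilyloxy)methyl]-2-(chloroethynyloxy)-5-methylbenzene | ClC#COc1c(OCc2ccccc2)cc(C)cc1CO[Si](C)(C)C(C)(C)C | intermediate
19 | lithium acetylide of the aryl ethynyl ether: ({2-(benzyloxy)-6-[(tert-butyldimethylsilyloxy)methyl]-4-methylphenoxy}ethynyl)lithium | [Li]C#COc1c(OCc2ccccc2)cc(C)cc1CO[Si](C)(C)C(C)(C)C | intermediate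
20 | 3-{2-(benzyloxy)-6-[(tert-butyldimethylsilyloxy)methyl]-4-methylphenoxy}prop-2-yn-1-ol | OCC#COc1c(OCc2ccccc2)cc(C)cc1CO[Si](C)(C)C(C)(C)C | intermediate
21 | 1-(benzyloxy)-3-[(tert-butyldimethylsilyloxy)methyl]-2-{[3-(4-methoxybenzyloxy)prop-1-yn-1-yl]oxy}-5-methylbenzene | COc1ccc(COCC#COc2c(OCc3ccccc3)cc(C)cc2CO[Si](C)(C)C(C)(C)C)cc1 | intermediate
22 | (3E,5R)-7-methyl-5,7-bis(triethylsilyloxy)octa-1,3-dien-1-one (vinylketene) | O=C=C/C=C/[C@H](O[Si](CC)(CC)CC)CC(C)(C)O[Si](CC)(CC)CC | intermediate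
23 | 3-{2-(benzyloxy)-6-[(tert-butyldimethylsilyloxy)methyl]-4-methylphenoxy}-2-[(4-methoxybenzyloxy)methyl]-4-[(1E,3R)-5-methyl-3,5-bis(triethylsilyloxy)hex-1-en-1-yl]cyclobut-2-en-1-one (both C4 epimers) | O=C1C(COCc2ccc(OC)cc2)=C(Oc2c(OCc3ccccc3)cc(C)cc2CO[Si](C)(C)C(C)(C)C)C1/C=C/[C@H](O[Si](CC)(CC)CC)CC(C)(C)O[Si](CC)(CC)CC | intermediate
24 | (3E,5E,7R)-3-{2-(benzyloxy)-6-[(tert-butyldimethylsilyloxy)methyl]-4-methylphenoxy}-2-[(4-methoxybenzyloxy)methyl]-9-methyl-7,9-bis(triethylsilyloxy)deca-1,3,5-trien-1-one (dienylketene) | O=C=C(COCc1ccc(OC)cc1)/C(Oc1c(OCc2ccccc2)cc(C)cc1CO[Si](C)(C)C(C)(C)C)=C\C=C\[C@H](O[Si](CC)(CC)CC)CC(C)(C)O[Si](CC)(CC)CC | intermediate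
25 | 3-{2-(benzyloxy)-6-[(tert-butyldimethylsilyloxy)methyl]-4-methylphenoxy}-2-[(4-methoxybenzyloxy)methyl]-6-[(1R)-3-methyl-1,3-bis(triethylsilyloxy)butyl]cyclohexa-2,4-dien-1-one (both C6 epimers) | O=C1C(COCc2ccc(OC)cc2)=C(Oc2c(OCc3ccccc3)cc(C)cc2CO[Si](C)(C)C(C)(C)C)C=CC1[C@H](O[Si](CC)(CC)CC)CC(C)(C)O[Si](CC)(CC)CC | intermediate
26 | 3-{2-(benzyloxy)-6-[(tert-butyldimethylsilyloxy)methyl]-4-methylphenoxy}-2-[(4-methoxybenzyloxy)methyl]-6-[(1R)-3-methyl-1,3-bis(triethylsilyloxy)butyl]phenol | Oc1c([C@H](O[Si](CC)(CC)CC)CC(C)(C)O[Si](CC)(CC)CC)ccc(Oc2c(OCc3ccccc3)cc(C)cc2CO[Si](C)(C)C(C)(C)C)c1COCc1ccc(OC)cc1 | intermediate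
27 | 1-{2-(benzyloxy)-6-[(tert-butyldimethylsilyloxy)methyl]-4-methylphenoxy}-3-methoxy-2-[(4-methoxybenzyloxy)methyl]-4-[(1R)-3-methyl-1,3-bis(triethylsilyloxy)butyl]benzene | COc1c([C@H](O[Si](CC)(CC)CC)CC(C)(C)O[Si](CC)(CC)CC)ccc(Oc2c(OCc3ccccc3)cc(C)cc2CO[Si](C)(C)C(C)(C)C)c1COCc1ccc(OC)cc1 | intermediate
28 | {6-[2-(benzyloxy)-6-[(tert-butyldimethylsilyloxy)methyl]-4-methylphenoxy]-2-methoxy-3-[(1R)-3-methyl-1,3-bis(triethylsilyloxy)butyl]phenyl}methanol | COc1c([C@H](O[Si](CC)(CC)CC)CC(C)(C)O[Si](CC)(CC)CC)ccc(Oc2c(OCc3ccccc3)cc(C)cc2CO[Si](C)(C)C(C)(C)C)c1CO | intermediate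
29 | 6-[2-(benzyloxy)-6-[(tert-butyldimethylsilyloxy)methyl]-4-methylphenoxy]-2-methoxy-3-[(1R)-3-methyl-1,3-bis(triethylsilyloxy)butyl]benzaldehyde | COc1c([C@H](O[Si](CC)(CC)CC)CC(C)(C)O[Si](CC)(CC)CC)ccc(Oc2c(OCc3ccccc3)cc(C)cc2CO[Si](C)(C)C(C)(C)C)c1C=O | intermediate
30 | 6-[2-(benzyloxy)-6-[(tert-butyldimethylsilyloxy)methyl]-4-methylphenoxy]-2-methoxy-3-[(1R)-3-methyl-1,3-bis(triethylsilyloxy)butyl]benzoic acid | COc1c([C@H](O[Si](CC)(CC)CC)CC(C)(C)O[Si](CC)(CC)CC)ccc(Oc2c(OCc3ccccc3)cc(C)cc2CO[Si](C)(C)C(C)(C)C)c1C(=O)O | intermediate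
31 | 6-{2-hydroxy-6-[(tert-butyldimethylsilyloxy)methyl]-4-methylphenoxy}-2-methoxy-3-[(1R)-3-methyl-1,3-bis(triethylsilyloxy)butyl]benzoic acid | COc1c([C@H](O[Si](CC)(CC)CC)CC(C)(C)O[Si](CC)(CC)CC)ccc(Oc2c(O)cc(C)cc2CO[Si](C)(C)C(C)(C)C)c1C(=O)O | intermediate
32 | 6-[2-hydroxy-6-(hydroxymethyl)-4-methylphenoxy]-3-[(1R)-1,3-dihydroxy-3-methylbutyl]-2-methoxybenzoic acid | COc1c([C@H](O)CC(C)(C)O)ccc(Oc2c(O)cc(C)cc2CO)c1C(=O)O | target

**Step count and risks**

Total steps: 19. Longest linear sequence: 14 (steps 6 to 12, step 13, steps 14 to 19).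

Most likely to fail:

1. Step 13. Capture of the short-lived vinylketene by the comparatively electron-poor aryloxyalkyne may be slower than ketene dimerisation or decay, or the cyclobutenone may not open and close cleanly. The fallback sets out from 9 and comes back to the route at 27; it uses the proven, more electron-rich siloxyalkyne class and makes the diaryl ether afterwards. Kowalski homologation of ethyl (4-methoxybenzyloxy)acetate (CH2Br2, lithium 2,2,6,6-tetramethylpiperidide, then n-BuLi) and O-silylation with iPr3SiOTf should give siloxyalkyne F1. The same photochemical benzannulation with 9 should give resorcinol monosilyl ether F2. MeI/K2CO3 then gives methyl ether F3, and one equivalent of Bu4NF at −20 °C should free only the aryl silyl ether to give phenol F4. For the ring B partner, 2-fluoro-5-methylphenol is benzylated (BnBr, K2CO3) to fluoroarene F5 and formylated next to fluorine (LiN(iPr)2, then DMF) to fluoroaldehyde F6. Nucleophilic aromatic substitution of F6 by F4 (K2CO3, DMF, 90 °C) should give diaryl ether aldehyde F7; NaBH4 gives benzylic alcohol F8, and TBSCl/imidazole gives 27.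

2. Step 11. On lithiation the dichlorovinyl ether may expel the hindered aryloxide instead of chloride, or the lithium aryloxyacetylide may decay before it meets the slowly depolymerising formaldehyde. The fallback sets out from 12 and comes back at 21, so it also bypasses step 8. NaBH4 reduces 12 to diol F9, and TBSCl (1 equiv)/imidazole should silylate the primary hydroxyl in preference to the hindered, hydrogen-bonded phenol to give phenol F10. 1,1-Dibromoalkene F11 (Ramirez olefination of (4-methoxybenzyloxy)acetaldehyde with CBr4/PPh3) is coupled with F10 under copper catalysis (CuI, 2,2'-bipyridine, K3PO4, toluene, 110 °C) to give bromo enol ether F12. KOtBu in THF then eliminates HBr to give 21 directly, with the three-carbon unit already in place.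

3. Step 3. Discrimination between the primary and the secondary silyl ether in the oxidative desilylation may be incomplete, or the α-silyloxy aldehyde may epimerise during the amine-induced collapse. The fallback sets out from 2 and comes back at 5. PivCl/pyridine at −20 °C should acylate only the primary hydroxyl to give pivalate F13; TESOTf/2,6-lutidine gives bis-silyl ether F14; iBu2AlH at −78 °C removes the pivalate to give primary alcohol F15; Parikh–Doering oxidation (SO3·pyridine, DMSO, iPr2NEt, 0 °C) gives 5.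

**Further compounds**

F1 | step 13 | triisopropyl{[3-(4-methoxybenzyloxy)prop-1-yn-1-yl]oxy}silane | COc1ccc(COCC#CO[Si](C(C)C)(C(C)C)C(C)C)cc1
F2 | step 13 | 2-[(4-methoxybenzyloxy)methyl]-6-[(1R)-3-methyl-1,3-bis(triethylsilyloxy)butyl]-3-(triisopropylsilyloxy)phenol | Oc1c([C@H](O[Si](CC)(CC)CC)CC(C)(C)O[Si](CC)(CC)CC)ccc(O[Si](C(C)C)(C(C)C)C(C)C)c1COCc1ccc(OC)cc1
F3 | step 13 | {3-methoxy-2-[(4-methoxybenzyloxy)methyl]-4-[(1R)-3-methyl-1,3-bis(triethylsilyloxy)butyl]phenoxy}triisopropylsilane | COc1c([C@H](O[Si](CC)(CC)CC)CC(C)(C)O[Si](CC)(CC)CC)ccc(O[Si](C(C)C)(C(C)C)C(C)C)c1COCc1ccc(OC)cc1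
F4 | step 13 | 3-methoxy-2-[(4-methoxybenzyloxy)methyl]-4-[(1R)-3-methyl-1,3-bis(triethylsilyloxy)butyl]phenol | COc1c([C@H](O[Si](CC)(CC)CC)CC(C)(C)O[Si](CC)(CC)CC)ccc(O)c1COCc1ccc(OC)cc1
F5 | step 13 | 1-(benzyloxy)-2-fluoro-5-methylbenzene | Cc1ccc(F)c(OCc2ccccc2)c1
F6 | step 13 | 3-(benzyloxy)-2-fluoro-5-methylbenzaldehyde | O=Cc1cc(C)cc(OCc2ccccc2)c1F
F7 | step 13 | 3-(benzyloxy)-2-{3-methoxy-2-[(4-methoxybenzyloxy)methyl]-4-[(1R)-3-methyl-1,3-bis(triethylsilyloxy)butyl]phenoxy}-5-methylbenzaldehyde | COc1c([C@H](O[Si](CC)(CC)CC)CC(C)(C)O[Si](CC)(CC)CC)ccc(Oc2c(OCc3ccccc3)cc(C)cc2C=O)c1COCc1ccc(OC)cc1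
F8 | step 13 | (3-(benzyloxy)-2-{3-methoxy-2-[(4-methoxybenzyloxy)methyl]-4-[(1R)-3-methyl-1,3-bis(triethylsilyloxy)butyl]phenoxy}-5-methylphenyl)methanol | COc1c([C@H](O[Si](CC)(CC)CC)CC(C)(C)O[Si](CC)(CC)CC)ccc(Oc2c(OCc3ccccc3)cc(C)cc2CO)c1COCc1ccc(OC)cc1
F9 | step 11 | 2-(benzyloxy)-6-(hydroxymethyl)-4-methylphenol | OCc1cc(C)cc(OCc2ccccc2)c1O
F10 | step 11 | 2-(benzyloxy)-6-[(tert-butyldimethylsilyloxy)methyl]-4-methylphenol | CC(C)(C)[Si](C)(C)OCc1cc(C)cc(OCc2ccccc2)c1O
F11 | step 11 | 1-{[(3,3-dibromoprop-2-en-1-yl)oxy]methyl}-4-methoxybenzene | COc1ccc(COCC=C(Br)Br)cc1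
F12 | step 11 | 1-(benzyloxy)-2-{[(1Z)-1-bromo-3-(4-methoxybenzyloxy)prop-1-en-1-yl]oxy}-3-[(tert-butyldimethylsilyloxy)methyl]-5-methylbenzene | COc1ccc(COC/C=C(Br)/Oc2c(OCc3ccccc3)cc(C)cc2CO[Si](C)(C)C(C)(C)C)cc1
F13 | step 3 | (2R)-2,4-dihydroxy-4-methylpentyl pivalate | CC(C)(C)C(=O)OC[C@H](O)CC(C)(C)O
F14 | step 3 | (2R)-4-methyl-2,4-bis(triethylsilyloxy)pentyl pivalate | CC(C)(C)C(=O)OC[C@H](O[Si](CC)(CC)CC)CC(C)(C)O[Si](CC)(CC)CC
F15 | step 3 | (2R)-4-methyl-2,4-bis(triethylsilyloxy)pentan-1-ol | OC[C@H](O[Si](CC)(CC)CC)CC(C)(C)O[Si](CC)(CC)CC
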